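Maple leaves about 24.1 % of its starting material unconverted from 50.0 h to 120 h, and birch, with less free catalyst, leaves 40.7 % at 40.0 h.

| flask | starting material | free catalyst | remark | time |
|---|---|---|---|---|
| maple | 1.8 M | 1.8 mM | the very flask that is asked about, followed so far |  |
| birch | 1.8 M | 1.2 mM | run made earlier |  |
| flask | 1.8 M | 1.8 mM |  | 8.0 d |

| run | time / h | target / % | starting material / % |
|---|---|---|---|
| maple | 10.0 | 49.5 | 48.1 |
| maple | 15.0 | 60.7 | 36.4 |
| maple | 20.0 | 65.2 | 31.3 |
| maple | 30.0 | 66.8 | 25.8 |
| maple | 50.0 | 64.3 | 22.9 |
| maple | 72.0 | 61.4 | 24.6 |
| maple | 120 | 47.8 | 24.9 |
| birch | 3.00 | 13.4 | 86.4 |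
| birch | 4.00 | 18.5 | 81.8 |
| birch | 6.00 | 24.7 | 73.0 |
| birch | 10.0 | 36.3 | 62.7 |
| birch | 15.0 | 45.9 | 50.5 |
| birch | 25.0 | 52.9 | 42.6 |
| birch | 40.0 | 53.5 | 40.7 |

(scatter of a reading: 1 percentage point)

- east: change nothing and wait 2.5 d more
- south-east: at 8.0 d take out 90 % of the target then present, then wait 2.5 d
- west: at 8.0 d add free catalyst, 50.0 % of the amount charged, then wait 2.5 d

- percentages count the starting material that a species holds: one spent catalyst counts as two
- what is taken out of target is counted as made
- reactions considered so far: starting material + free catalyst -> catalyst intermediate A; catalyst intermediate A -> catalyst intermediate B; catalyst intermediate B -> free catalyst + target; target -> over-reaction product; catalyst intermediate A + target -> spent catalyst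
- additions bring no volume worth counting

* target, in percent of the starting material first charged, at 8.0 d
* the option that brings most further target ("none" if no option brings more than 2 percentage points) (east / south-east / west / none)
* target present, with what was taken out counted in, in percent of the starting material first charged, after east
* target present, with what was taken out counted in, in percent of the starting material first charged, after south-east

I build the flask one process at a time. The working round by itself returns its catalyst, so the charge allows 100 % of target.

Now I add catalyst intermediate A + target → spent catalyst. Catalyst intermediate A goes forward with a fixed rate constant or meets target at a rate proportional to [target], so the partition ratio falls as [target] rises. Catalyst lost per target made grows with [target], and summing over the run gives a square law, with target made counted as target present: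

maple: [made]²/[free catalyst]₀ = 1040 M
birch: [made]²/[free catalyst]₀ = 949 M
mean: G = 993 M

I call G the catalyst budget: the square of the target made, per catalyst charged, when the last catalyst is lost. Read from the readings, it stops the flask at 74.3 % made.

Last I add target → over-reaction product, read from maple between 50.0 h and 120 h:

k = 0.00424 h⁻¹
now = 35.2 %
east = 27.3 %
south-east = 34.4 %

For west, the added catalyst buys a further amount x, with [target]x + x²/2 = G[added]/2:

x = 28.0 %

That is more than the leftover, so the starting material is the limiting reagent, and west ends near 46.0 %.

The forecast gives 36 %, 28 %, 35.2 % and west, on the words “The catalyst is irreversibly dead.”, with its now above mine.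

The flask gives 38.9 %, 31.4 % after east, 38.2 % after south-east, and west as best, with 12 percentage points further target.

    starting material + free catalyst → catalyst intermediate A (k = 150 M⁻¹ h⁻¹)
    catalyst intermediate A → catalyst intermediate B (k = 99.0 h⁻¹)
    catalyst intermediate B → free catalyst + target (k = 4700 h⁻¹)
    target → over-reaction product (k = 0.00360 h⁻¹)
    catalyst intermediate A + target → spent catalyst (k = 0.200 M⁻¹ h⁻¹)

The neighbouring flask holds 0.45 M of starting material with the same catalyst charge as the asked flask. With [made] equal to that charge of starting material, the budget puts the catalyst lost in the neighbouring flask at [made]²/(G[free catalyst]₀) = 11.3 % of the catalyst charged. At 192 h the neighbouring flask holds 0 % of its starting material and 88.8 % of its catalyst as free catalyst, with spent catalyst at 11.2 %.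

All runs stem from a simulated flask for substances that don't exist; noise was put on by code.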